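I was asked whether the excess of right-handed substrate in this flask, a racemate resolved by a single-handed catalyst, reaches 80% by 40 min, and how high it climbs.

| setting | midnight | flask |
|---|---|---|
| left-handed substrate | 1 M | 1.0 M |
| right-handed substrate | 1 M | 1.0 M |
| solid reagent | 1.1 M | 1.10 M |
| precatalyst | 25 mM | 25 mM |
| remark | the very flask that is asked about, followed so far |  |
| time |  | 40 min |

midnight run (percent of the left-handed substrate and right-handed substrate together charged)

| time / min | right-handed substrate / % | left-handed substrate / % |
|---|---|---|
| 0.833 | 51.1 | 47.7 |
| 2.50 | 50.0 | 41.3 |
| 4.00 | 48.9 | 33.1 |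
| 6.00 | 48.8 | 22.4 |
| 10.0 | 50.4 | 11.7 |
| 12.0 | 48.7 | 8.0 |

(readings scatter by 1 percentage point)

1. whether the excess of right-handed substrate over left-handed substrate among what is left of the two reaches 80% by 40 min (no / yes)
2. the highest excess of right-handed substrate over left-handed substrate among what is left of the two up to 40 min

- free catalyst is single-handed; left-handed substrate and right-handed substrate are mirror images of each other, charged as a racemate, each of them at the stated concentration
- solid, in amounts per volume of the solution: solid reagent
- at the start none of the solid reagent is in solution

I began with a ledger of the solid reagent, the limiting reagent for the two substrates together. I assumed one mole per mole of substrate. Of the 1.1 M charged, the left-handed substrate had taken about 0.840 M by the reading at 12.0 min. The 0.160 M of it still standing would take that amount more. That left 0.100 M over for the right-handed substrate, and the books closed.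

Then I counted half-lives. From 6.00 min to 12.0 min the left-handed substrate in the midnight run read 22.4% and then 8.0%. That gave 4.04 min as a reading of its half-life, the time for it to drop by a factor of 2. The wanted excess needed it at 5.41%, which was 0.564 half-lives past 12.0 min, so about 14.3 min.

But the ledger warned me. If the rate followed the reagent left, falling from 0.260 M to 0.100 M, the half-life would stretch by up to 2.60 times. Even stretched throughout, the count gave 17.9 min, earlier than the limit. So I said yes. For the top, the steady count gave 99.7% and the stretched count 95.0%.

The forecast said yes and gave the single figure 99%, inside my range: a rate following the solid still “drives the left-handed substrate to near zero”.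

The flask gave yes and 97.1%.

    partner + catalyst intermediate A → free catalyst + left-handed product (k = 0.260 L mol⁻¹ s⁻¹)
    partner + catalyst intermediate B → free catalyst + right-handed product (k = 0.00540 L mol⁻¹ s⁻¹)
    left-handed product ⇌ right-handed product (k = 2.00 × 10⁻⁴ s⁻¹)
    solid reagent ⇌ partner, rate k4*(cs4 - [partner]) while solid is left; crystals form when [partner] > cs4 (solubility = 0.810 M, k = 0.0200 s⁻¹)
    free catalyst + right-handed substrate ⇌ catalyst intermediate B (K = 0.550 L mol⁻¹, k = 0.240 L mol⁻¹ s⁻¹)
    free catalyst + left-handed substrate ⇌ catalyst intermediate A (K = 3.60 L mol⁻¹, k = 0.590 L mol⁻¹ s⁻¹)
    precatalyst → free catalyst (k = 0.0110 s⁻¹)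

At 40.0 min the partner in the flask, the dissolved form of the solid reagent, stood at 0.0952 M, close to the 0.100 M of the ledger. From 20.0 min to 40.0 min the left-handed substrate in the flask went from 3.72% to 0.713%. That is a half-life of 8.39 min, which is 2.08 times the 4.04 min read at first.

The readings come from a simulation from invented constants; scatter was added.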